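The data were generated by integration from invented constants, and the scatter is random.

Which way of bringing the same charges together leaves the most solvolysis product after 8.0 h: starting material fed, first nucleophile fed, or everything at once?

common to all: gas 130 mM (held)

| run | starting material | first nucleophile | remark | time |
|---|---|---|---|---|
| spring | 0.30 M | 0.30 M | run made earlier |  |
| autumn | 0.30 M | 0.45 M | run made earlier |  |
| Friday's | 0.30 M (fed, over 1.5 h) | 0.300 M | all else is in the flask from the start; the feed brings no volume worth counting | 8.0 h |
| Tuesday's | 0.30 M | 0.300 M | everything together at the start | 8.0 h |
| Saturday's | 0.30 M | 0.300 M (fed, over 1.5 h) | all else is in the flask from the start; the feed brings no volume worth counting | 8.0 h |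

1. the flask with the highest amount of solvolysis product, in percent of the starting material charged ("all alike" if they lie within 1.5 percentage points) (Friday's / Tuesday's / Saturday's / all alike)
2. final solvolysis product, as a percentage of the starting material charged, in Friday's
3. final solvolysis product, as a percentage of the starting material charged, in Tuesday's
4. final solvolysis product, as a percentage of the starting material charged, in Saturday's

- the numbers in the tables scatter by 2 percentage points (one standard deviation)
- at the start none of the gas is in solution

spring run (percent of the starting material charged)

| time / h | solvolysis product / % | target / % | starting material / % |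
|---|---|---|---|
| 0.833 | 51 | 50 | 0 |
| 1.50 | 51 | 48 | 0 |
| 2.50 | 52 | 40 | 4 |
| 3.00 | 53 | 44 | 0 |
| 4.00 | 51 | 42 | 0 |
| 5.00 | 51 | 41 | 1 |

autumn run (percent of the starting material charged)

| time / min | solvolysis product / % | target / % | starting material / % |
|---|---|---|---|
| 6.00 | 19 | 28 | 32 |
| 20.0 | 36 | 53 | 4 |
| 30.0 | 39 | 55 | 0 |
| 50.0 | 43 | 58 | 0 |
| 80.0 | 40 | 59 | 1 |
| 90.0 | 40 | 58 | 2 |

(each reading ± 2 percentage points)

We read the autumn table down its starting-material column. The first row shows 32% left at 6.00 min, so a first-order decay gives a rate constant k = 0.190 min⁻¹ and a lifetime τ = 1/k = 5.27 min. By 30.0 min that column reads 0%, and from there the solvolysis column stays between 39% and 43%, so the split is made while starting material lasts.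

The first spring row has solvolysis product at 51% and target at 50%. We take that level split to belong to a mean first nucleophile of 0.225 M.

So we count turnovers. N = tf/τ = 17.1, the number of starting-material lifetimes that pass during a feed of length tf, is a Damköhler number. In Saturday's flask, one lifetime brings in 0.0176 M of first nucleophile, far less than that spring mean. If target over solvolysis product goes with the nucleophile present, our own reckoning for Saturday's is 92.8% solvolysis product. Tuesday's has the spring charges, so we read it from the spring column, near 51%.

The forecast names Saturday's, with 90% (83% to 95%) there, 51.5% (48% to 55%) for Friday's and 51.5% (49.5% to 53.5%) for Tuesday's. Its ground for Saturday's is: “Starting material is gone before much nucleophile arrives”. Its Saturday figure lies below ours.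

Saturday's gives 89.8%, against 53.0% in Tuesday's and 49.2% in Friday's. At 1.50 h, the end of its feed, Saturday's already holds 89.8% solvolysis product, with 92.0% of its first nucleophile unused. Its shortfall from full solvolysis is 10.2%: at 8.00 h target and over-reaction product together hold 8.00%, and other capture product holds 2.14%. We carry the first of these on, beside the 0.0176 M fed per lifetime at N = 17.1.

    second nucleophile + intermediate → other capture product (k = 2.40 M⁻¹ min⁻¹)
    first nucleophile + intermediate → target (k = 0.800 M⁻¹ min⁻¹)
    starting material + target → side product (k = 0.00330 M⁻¹ min⁻¹)
    gas ⇌ second nucleophile, rate k4*(csat - [second nucleophile]) (kL = 0.00360 min⁻¹)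
    starting material → intermediate (k = 0.180 min⁻¹)
    second nucleophile + target → over-reaction product (k = 0.00690 M⁻¹ min⁻¹)
    intermediate → solvolysis product (k = 0.210 min⁻¹)

Take the neighbour of Saturday's with 0.51 M of first nucleophile. N stays 17.1 and one lifetime now brings 0.0298 M. Our reckoning lets target and over-reaction product grow in step with that, to 13.6%, and keeps other capture product at 2.14%, which puts solvolysis product at 84.3%. That flask gives 85.4%, with 12.6% in target and over-reaction product and 2.01% in other capture product.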